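The plan rests on one feature of ring C: C3 is a bare CH2 lying between the stereocentre C2 and the carbonyl carbon C4. Excising it shrinks the dihydropyranone to a furan. The target is therefore traced to a 2-(3,4-dimethoxyphenyl)-3-silyloxybenzofuran that already carries the 5-benzyloxy-4,6-dimethoxy pattern of ring A. A chiral iodomethylzinc reagent hands the carbon back to the enol ether double bond, forming C2–C3, C3–C4 and both bridgehead stereocentres in one operation. Freeing the cyclopropanol and opening it with base then cuts the shared C2–C4 bond, which enlarges the ring and relays the chirality to C2. A triethylsilyl ether is chosen over trimethylsilyl for robustness.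

Key step: step 8

Assumption: the facial sense of the dipeptide–zinc carbenoid on the benzofuran cannot be predicted, so the choice between the two equally available ligand antipodes is to be settled on the first run. Flavanone numbering (O1, C2, C3, C4, C4a to C8a) is used in the discussion.

Step 1
Reactants: 1 syringaldehyde (4-hydroxy-3,5-dimethoxybenzaldehyde)
Product: 2 4-(benzyloxy)-3,5-dimethoxybenzaldehyde
Conditions: BnBr, K2CO3, DMF, 60 °C
Reagents that add atoms: benzyl bromide, BrCc1ccccc1
Why: Williamson etherification of the acidic para-formyl phenol should be clean, and the benzyl ether masks the future C6 hydroxyl through every later step yet leaves under neutral hydrogenolysis.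

Step 2
Reactants: 2 4-(benzyloxy)-3,5-dimethoxybenzaldehyde
Product: 4 4-(benzyloxy)-3,5-dimethoxyphenol, via aryl formate 3 (not isolated)
Conditions: mCPBA, CH2Cl2, 0 °C → rt; aq. NaHCO3 wash; then K2CO3 (cat.), MeOH, rt
Reagents that add atoms: mCPBA (3-chloroperoxybenzoic acid), OOC(=O)c1cccc(Cl)c1
Why: In this Baeyer–Villiger oxidation the electron-rich aryl group migrates in preference to hydride, and base-catalysed methanolysis of the formate frees a mirror-symmetric phenol whose two ortho positions are equivalent.

Step 3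
Reactants: 5 methyl 2-(3,4-dimethoxyphenyl)acetate
Product: 6 methyl 2-diazo-2-(3,4-dimethoxyphenyl)acetate
Conditions: p-ABSA, DBU, MeCN, 0 °C → rt
Reagents that add atoms: 4-acetamidobenzenesulfonyl azide (p-ABSA), CC(=O)Nc1ccc(cc1)S(=O)(=O)N=[N+]=[N-]
Why: Regitz diazo transfer onto the benzylic, ester-activated CH2 is routine for arylacetates and avoids bromination, which would attack the veratryl ring.

Step 4
Reactants: 4 4-(benzyloxy)-3,5-dimethoxyphenol; 6 methyl 2-diazo-2-(3,4-dimethoxyphenyl)acetate
Product: 7 methyl 2-[4-(benzyloxy)-3,5-dimethoxyphenoxy]-2-(3,4-dimethoxyphenyl)acetate (racemic)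
Conditions: Rh2(OAc)4 (1 mol%), CH2Cl2, rt, slow addition of 6
Reagents that add atoms: none
Why: Rhodium carbenoid O–H insertion into the unhindered phenol (oxonium ylide, then proton shift) outruns arene or C–H attack and makes the O1–C2 bond; the new stereocentre is racemic and is erased in step 7.

Step 5
Reactants: 7 methyl 2-[4-(benzyloxy)-3,5-dimethoxyphenoxy]-2-(3,4-dimethoxyphenyl)acetate
Product: 8 2-[4-(benzyloxy)-3,5-dimethoxyphenoxy]-2-(3,4-dimethoxyphenyl)acetic acid (racemic)
Conditions: LiOH, THF–MeOH–H2O, rt; then 1 M HCl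
Reagents that add atoms: lithium hydroxide, [Li+].[OH-]
Why: Ordinary saponification of a methyl ester touches none of the aryl ethers present.

Step 6
Reactants: 8 2-[4-(benzyloxy)-3,5-dimethoxyphenoxy]-2-(3,4-dimethoxyphenyl)acetic acid
Product: 10 5-(benzyloxy)-2-(3,4-dimethoxyphenyl)-4,6-dimethoxybenzofuran-3(2H)-one (racemic), via mixed trifluoroacetic anhydride 9 (not isolated)
Conditions: (CF3CO)2O, CH2Cl2, 0 °C → rt, argon; then aq. NaHCO3
Reagents that add atoms: trifluoroacetic anhydride, O=C(OC(=O)C(F)(F)F)C(F)(F)F (its atoms are held only in 9, none in 10)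
Why: In this intramolecular Friedel–Crafts acylation the attacked carbon is ortho to two oxygens and para to a third, the two ortho sites are equivalent so only one regioisomer can form, and the absence of a strong Lewis acid spares the benzyl ether and the peri methoxy group and limits decarbonylation.

Step 7
Reactants: 10 5-(benzyloxy)-2-(3,4-dimethoxyphenyl)-4,6-dimethoxybenzofuran-3(2H)-one
Product: 11 {[5-(benzyloxy)-2-(3,4-dimethoxyphenyl)-4,6-dimethoxybenzofuran-3-yl]oxy}triethylsilane
Conditions: Et3SiOTf, Et3N, CH2Cl2, 0 °C, argon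
Reagents that add atoms: triethylsilyl triflate, CC[Si](CC)(CC)OS(=O)(=O)C(F)(F)F
Why: Soft enolisation and O-silylation of the doubly activated C2–H ketone is driven by aromatisation to the benzofuran, and the triethylsilyl ether allows purification on deactivated silica where a trimethylsilyl ether would hydrolyse.

Step 8
Reactants: 11 {[5-(benzyloxy)-2-(3,4-dimethoxyphenyl)-4,6-dimethoxybenzofuran-3-yl]oxy}triethylsilane; 12 diiodomethane
Product: 13 (1aR,6bR)-5-(benzyloxy)-1a-(3,4-dimethoxyphenyl)-4,6-dimethoxy-6b-(triethylsilyloxy)-1a,6b-dihydro-1H-cyclopropa[b]benzofuran (cis-fused)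
Conditions: Et2Zn, CH2I2, N-Boc-Val-Pro-OMe (stoichiometric; L,L or D,D, whichever enantiomer leads to the 1aR,6bR product), CH2Cl2, −40 → 0 °C; pyridine, then aq. NaHCO3
Reagents that add atoms: diiodomethane (12), ICI
Why: Proposed new method: the C2=C3 bond of 11 carries the ring oxygen on one terminus and the silyloxy group on the other and is only weakly tied into furan aromaticity, so it should attack the electrophilic CH2 of the ligand-bound iodomethylzinc species through the concerted butterfly transition state while iodide passes to zinc. The closest known reaction type is the Simmons–Smith (Furukawa) cyclopropanation of silyl enol ethers, including its enantioselective form with N-Boc-dipeptide zinc carbenoids; a benzofuran double bond has not been shown to take part. The three-membered ring closes by suprafacial [2+1] methylene transfer, both C–C bonds forming on the same face, so only the cis-fused 2-oxabicyclo[3.1.0]hexane can arise, and its outer rim O1–C2–C3–C4–C4a–C8a is already ring C of the target. The relative configuration of C1a and C6b is thus dictated by the ring fusion, and their absolute configuration (1aR,6bR) by the chiral ligand on zinc, which has to tell the flat benzo-fused flank of the alkene from the flank bearing the rotatable veratryl group. Chemoselectivity is secured by the substrate, since this is its only non-benzenoid π bond and zinc carbenoids leave arenes, aryl methyl ethers and the benzyl ether untouched. The triethylsilyl ether should withstand the ZnI2 that builds up, and the cold pyridine quench prevents Lewis acid opening of the electron-rich cyclopropane.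

Step 9
Reactants: 13 (1aR,6bR)-5-(benzyloxy)-1a-(3,4-dimethoxyphenyl)-4,6-dimethoxy-6b-(triethylsilyloxy)-1a,6b-dihydro-1H-cyclopropa[b]benzofuran
Product: 15 (2S)-6-(benzyloxy)-2-(3,4-dimethoxyphenyl)-5,7-dimethoxychroman-4-one, via free cyclopropanol 14 (not isolated)
Conditions: TBAF/AcOH (1:1, 1.1 equiv), THF–MeOH 1:3, −20 °C; then K2CO3 (0.3 equiv), −20 → 0 °C; AcOH quench
Reagents that add atoms: none
Why: Proposed new method: buffered fluoride removes the silyl group without acid or strong base, and catalytic carbonate in methanol then forms the cyclopropanolate, whose oxygen expels the C2–C4 bond because C2 is the only cyclopropane carbon able to bear negative charge (benzylic and oxygen-bearing) and because this cleavage releases the strain of both fused rings; methanol should protonate C2 at the rear lobe of the breaking bond (SE2 with inversion), which converts 1aR into 2S; the closest known reaction type is the base-induced homoketonisation of 2-arylcyclopropanols, which cleaves toward the benzylic carbon with inversion in protic media, but it has not been shown on a cyclopropa[b]benzofuranol or as a ring enlargement to a flavanone; low temperature, catalytic base and the acid quench keep retro-oxa-Michael racemisation of 15 out of play.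

Step 10
Reactants: 15 (2S)-6-(benzyloxy)-2-(3,4-dimethoxyphenyl)-5,7-dimethoxychroman-4-one
Product: 16 (2S)-2-(3,4-dimethoxyphenyl)-6-hydroxy-5,7-dimethoxychroman-4-one (target)
Conditions: H2 (1 atm), 10% Pd/C, EtOAc, rt
Reagents that add atoms: none
Why: Catalytic hydrogenolysis of the aryl benzyl ether runs under neutral conditions that neither enolise C3 nor open ring C, so C2 keeps its S configuration.

Compound list
1 | syringaldehyde | COc1cc(C=O)cc(OC)c1O | starting material
2 | 4-(benzyloxy)-3,5-dimethoxybenzaldehyde | COc1cc(C=O)cc(OC)c1OCc1ccccc1 | intermediate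
3 | 4-(benzyloxy)-3,5-dimethoxyphenyl formate | COc1cc(OC=O)cc(OC)c1OCc1ccccc1 | intermediate
4 | 4-(benzyloxy)-3,5-dimethoxyphenol | COc1cc(O)cc(OC)c1OCc1ccccc1 | intermediate
5 | methyl 2-(3,4-dimethoxyphenyl)acetate | COC(=O)Cc1ccc(OC)c(OC)c1 | starting material
6 | methyl 2-diazo-2-(3,4-dimethoxyphenyl)acetate | COC(=O)C(=[N+]=[N-])c1ccc(OC)c(OC)c1 | intermediate
7 | methyl 2-[4-(benzyloxy)-3,5-dimethoxyphenoxy]-2-(3,4-dimethoxyphenyl)acetate (racemic) | COC(=O)C(Oc1cc(OC)c(OCc2ccccc2)c(OC)c1)c1ccc(OC)c(OC)c1 | intermediate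
8 | 2-[4-(benzyloxy)-3,5-dimethoxyphenoxy]-2-(3,4-dimethoxyphenyl)acetic acid (racemic) | OC(=O)C(Oc1cc(OC)c(OCc2ccccc2)c(OC)c1)c1ccc(OC)c(OC)c1 | intermediate
9 | 2-[4-(benzyloxy)-3,5-dimethoxyphenoxy]-2-(3,4-dimethoxyphenyl)acetic trifluoroacetic anhydride (racemic) | O=C(OC(=O)C(F)(F)F)C(Oc1cc(OC)c(OCc2ccccc2)c(OC)c1)c1ccc(OC)c(OC)c1 | intermediate
10 | 5-(benzyloxy)-2-(3,4-dimethoxyphenyl)-4,6-dimethoxybenzofuran-3(2H)-one (racemic) | COc1ccc(C2Oc3cc(OC)c(OCc4ccccc4)c(OC)c3C2=O)cc1OC | intermediate
11 | {[5-(benzyloxy)-2-(3,4-dimethoxyphenyl)-4,6-dimethoxybenzofuran-3-yl]oxy}triethylsilane | COc1ccc(-c2oc3cc(OC)c(OCc4ccccc4)c(OC)c3c2O[Si](CC)(CC)CC)cc1OC | intermediate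
12 | diiodomethane | ICI | starting material
13 | (1aR,6bR)-5-(benzyloxy)-1a-(3,4-dimethoxyphenyl)-4,6-dimethoxy-6b-(triethylsilyloxy)-1a,6b-dihydro-1H-cyclopropa[b]benzofuran | COc1ccc([C@]23C[C@@]2(O[Si](CC)(CC)CC)c2c(cc(OC)c(OCc4ccccc4)c2OC)O3)cc1OC | intermediate
14 | (1aR,6bR)-5-(benzyloxy)-1a-(3,4-dimethoxyphenyl)-4,6-dimethoxy-1a,6b-dihydro-1H-cyclopropa[b]benzofuran-6b-ol | COc1ccc([C@]23C[C@@]2(O)c2c(cc(OC)c(OCc4ccccc4)c2OC)O3)cc1OC | intermediate
15 | (2S)-6-(benzyloxy)-2-(3,4-dimethoxyphenyl)-5,7-dimethoxychroman-4-one | COc1ccc([C@@H]2CC(=O)c3c(cc(OC)c(OCc4ccccc4)c3OC)O2)cc1OC | intermediate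
16 | (2S)-2-(3,4-dimethoxyphenyl)-6-hydroxy-5,7-dimethoxychroman-4-one | COc1ccc([C@@H]2CC(=O)c3c(cc(OC)c(O)c3OC)O2)cc1OC | target

Total step count: 10. Longest linear sequence: 9 (steps 1, 2, 4, 5, 6, 7, 8, 9, 10).

Steps most likely to fail

First, step 8. Methylene transfer may stall on the crowded tetrasubstituted double bond, which has to give up its furan conjugation, or the ligand sphere may discriminate poorly between the two faces. The fallback drops carbon insertion and builds ring C by known asymmetric conjugate arylation.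
- Setting out from 4, ortho-acetylation (Ac2O, BF3·OEt2) should give 1-[3-(benzyloxy)-6-hydroxy-2,4-dimethoxyphenyl]ethan-1-one F1.
- DMF dimethyl acetal converts it into (E)-1-[3-(benzyloxy)-6-hydroxy-2,4-dimethoxyphenyl]-3-(dimethylamino)prop-2-en-1-one F2.
- HCl in CH2Cl2 closes 6-(benzyloxy)-5,7-dimethoxy-4H-chromen-4-one F3.
- 1,4-Addition of 3,4-dimethoxyphenylboronic acid adds the aryl group to C2 and comes back to the route at 15. Conditions: Pd(OCOCF3)2, the t-BuPyOx antipode that delivers 2S, NH4PF6, H2O, ClCH2CH2Cl, 60 °C.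

Second, step 9. The opening may cleave a peripheral cyclopropane bond. Configuration may also leak through protonation of a planarised benzylic anion or through retro-oxa-Michael opening of ring C. The fallback keeps the inserted carbon but resets C2 by known catalysis, so the configuration of 13 no longer matters.
- Setting out from 13, FeCl3 in DMF at 0 °C is used. This is the one-electron oxidative ring expansion of siloxycyclopropanes, which breaks the internal bond through the alkoxy radical. With loss of HCl it should give 6-(benzyloxy)-2-(3,4-dimethoxyphenyl)-5,7-dimethoxy-4H-chromen-4-one F4.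
- Asymmetric hydrogenation of the pyranone ring ([Ru(cod)(2-methylallyl)2], chiral NHC salt SINpEt·HBF4, KOt-Bu, H2) leads to (2S,4S)-6-(benzyloxy)-2-(3,4-dimethoxyphenyl)-5,7-dimethoxychroman-4-ol F5.
- Dess–Martin oxidation of the carbinol comes back to the route at 15.

Third, step 6. The activated acyl species may decarbonylate, because loss of CO leaves a strongly stabilised oxybenzylic cation, or the acid liberated may strip the flanked benzyl ether. The fallback reverses the order of bond formation, making the aryl–carbonyl bond first and the O1–C2 bond last.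
- Setting out from 4, a Houben–Hoesch reaction with 3,4-dimethoxyphenylacetonitrile (ZnCl2, HCl, Et2O, 0 °C) gives 1-[3-(benzyloxy)-6-hydroxy-2,4-dimethoxyphenyl]-2-(3,4-dimethoxyphenyl)ethan-1-imine hydrochloride F6.
- Warm water hydrolyses it to 1-[3-(benzyloxy)-6-hydroxy-2,4-dimethoxyphenyl]-2-(3,4-dimethoxyphenyl)ethan-1-one F7.
- Regitz diazo transfer (p-ABSA, DBU, MeCN) gives 1-[3-(benzyloxy)-6-hydroxy-2,4-dimethoxyphenyl]-2-diazo-2-(3,4-dimethoxyphenyl)ethan-1-one F8.
- Rh2(OAc)4 in CH2Cl2 triggers intramolecular O–H insertion and comes back to the route at 10.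

Further compounds
F1 | step 8 | 1-[3-(benzyloxy)-6-hydroxy-2,4-dimethoxyphenyl]ethan-1-one | CC(=O)c1c(O)cc(OC)c(OCc2ccccc2)c1OC
F2 | step 8 | (E)-1-[3-(benzyloxy)-6-hydroxy-2,4-dimethoxyphenyl]-3-(dimethylamino)prop-2-en-1-one | CN(C)/C=C/C(=O)c1c(O)cc(OC)c(OCc2ccccc2)c1OC
F3 | step 8 | 6-(benzyloxy)-5,7-dimethoxy-4H-chromen-4-one | COc1cc2occc(=O)c2c(OC)c1OCc1ccccc1
F4 | step 9 | 6-(benzyloxy)-2-(3,4-dimethoxyphenyl)-5,7-dimethoxy-4H-chromen-4-one | COc1ccc(-c2cc(=O)c3c(cc(OC)c(OCc4ccccc4)c3OC)o2)cc1OC
F5 | step 9 | (2S,4S)-6-(benzyloxy)-2-(3,4-dimethoxyphenyl)-5,7-dimethoxychroman-4-ol | COc1ccc([C@@H]2C[C@H](O)c3c(cc(OC)c(OCc4ccccc4)c3OC)O2)cc1OC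
F6 | step 6 | 1-[3-(benzyloxy)-6-hydroxy-2,4-dimethoxyphenyl]-2-(3,4-dimethoxyphenyl)ethan-1-imine hydrochloride | Cl.N=C(Cc1ccc(OC)c(OC)c1)c1c(O)cc(OC)c(OCc2ccccc2)c1OC
F7 | step 6 | 1-[3-(benzyloxy)-6-hydroxy-2,4-dimethoxyphenyl]-2-(3,4-dimethoxyphenyl)ethan-1-one | O=C(Cc1ccc(OC)c(OC)c1)c1c(O)cc(OC)c(OCc2ccccc2)c1OC
F8 | step 6 | 1-[3-(benzyloxy)-6-hydroxy-2,4-dimethoxyphenyl]-2-diazo-2-(3,4-dimethoxyphenyl)ethan-1-one | O=C(C(=[N+]=[N-])c1ccc(OC)c(OC)c1)c1c(O)cc(OC)c(OCc2ccccc2)c1OC
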